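1. Every mole of target or of isomer of the product holds one mole of starting material and one of coupling partner. Keep the books in coupling partner, the limiting reagent: the flask charges 12.0 mM of it as solid reagent, less than its 20 mM of starting material.

| flask | starting material | solid reagent | precatalyst | remark | time |
|---|---|---|---|---|---|
| Sunday's | 28 mM | 0.60 equiv | 14 mol% | run made earlier |  |
| Tuesday's | 44 mM | 0.60 equiv | 14 mol% | run made earlier |  |
| flask | 20 mM | 0.600 equiv | 14 mol% |  | 8.0 h |

- Sunday's (time / h: isomer of the product / %, target / %): 0.833: 46.1, 2.7; 2.50: 46.1, 3.1; 4.00: 46.0, 2.3; 6.00: 45.7, 2.7; 10.0: 45.8, 2.9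
- Tuesday's (time / h: isomer of the product / %, target / %): 0.833: 49.2, 3.0; 2.50: 49.0, 2.8; 4.00: 48.6, 2.9; 6.00: 48.6, 2.8; 10.0: 49.3, 3.5

(scatter of a reading: 0.3 percentage points)

- given per volume of solution although it is solid: solid reagent
- what may be going on: starting material + coupling partner <-> target; starting material + coupling partner <-> isomer of the product; target + catalyst <-> isomer of the product + catalyst; precatalyst -> catalyst; solid reagent <-> coupling partner
- at the start none of the solid reagent is in solution

* ratio of isomer of the product to target at 1.0 min
* ratio of isomer of the product to target at 20 min
* ratio of isomer of the product to target at 8.0 h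
* which of isomer of the product and target there is more of at 8.0 h

2. Enter Sunday's run. Averaged over its readings, target and isomer of the product together hold 48.7% of the starting material charged, and the readings stay flat from first to last. Assume the solid reagent has dissolved completely. Debit the products: [coupling partner] = 3.17 mM and [starting material] = 14.4 mM.

3. Enter Tuesday's run likewise: products 51.9%, [coupling partner] = 3.55 mM, [starting material] = 21.1 mM.

4. Close the books with the closing quotient, ([target] + [isomer of the product]) / ([starting material][coupling partner]), an equilibrium constant for both products together. Sunday's run reads 0.299 /mM and Tuesday's 0.305 /mM; carry the mean, 0.302 /mM.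

5. Balance the flask. With x the product concentration, x = 0.302 /mM × (20 mM − x)(12.0 mM − x). My root is x = 9.19 mM, or 46.0% of the starting material charged.

6. Read the split from the pooled readings of both runs: isomer of the product to target is 16.5. The readings begin at 0.833 h, so my books give no early ratio.

7. The forecast gives 1 at 1.0 min, 10 at 20 min, 16.5 at 8.0 h, and isomer of the product ahead. Of the early pair it says: “the 1 min and 20 min values are guesses with wide ranges”.

The flask gives 6.14 at 1.0 min, 16.5 at 20 min and 16.5 at 8.0 h, so the forecast's early ratios are lower than the flask's.

starting material + coupling partner ⇌ target (K = 17.0 /M, k = 11.0 /M/s); starting material + coupling partner ⇌ isomer of the product (K = 280 /M, k = 3.40 /M/s); target + catalyst ⇌ isomer of the product + catalyst, rate k3*[catalyst]*[target] forward; the back reaction follows from the equilibrium constant (k = 3.60 /M/s); precatalyst → catalyst (k = 0.00510 /s); solid reagent ⇌ coupling partner, rate k5*(cs5 - [coupling partner]) while solid is left; crystals form when [coupling partner] > cs5 (solubility = 10.0 mM, k = 0.00360 /s) At 8.00 h the flask holds 43.2% isomer of the product and 2.62% target, and its closing quotient is 0.297 /mM. In the flask at 8.00 h, the relaxation half-life of the step to isomer of the product, taken alone with both directions together, is 0.197 min, far shorter than 8.0 h. Starting material stands at 54.2% at 4.00 h and 54.2% at 80.0 h. For a neighbouring flask with 1.00 equiv of solid reagent, the carried closing quotient of 0.302 /mM leaves 33.2% of the starting material, and that flask holds 33%.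

The runs come from a simulation with made-up constants.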